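**Strategy.** Ring A is cut at C2–C3 and C5–C10 (labdane numbering). C3–C4–C5 come from a chiral 3-(bromomethyl)butenolide whose γ-carbon is C6, the oxygenated carbon of ring B next to the ring fusion; C10–C1–C2 come from the dianion of methyl 2-methylacetoacetate. In one operation γ-alkylation and an intramolecular Michael addition forge both bonds, close ring A and set C5 and C10 from the single C6 stereocentre through a chair transition state. The lactone carbonyl later becomes the axial C19 methyl group. Ring B is then closed by a SmI2 ketyl–olefin cyclization (C8–C9), and the butenolide side chain is attached by a Negishi coupling.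

Key step: step 4

Remark on numbering: decalin C1–C10, side chain C11–C16 (C16 = butenolide CH), C17 = CH3 on C8, C18 = CH2O on C4, C19 = CH3 on C4, C20 = CH3 on C10; α/β are the faces of the final trans-decalin (C20 is β).

Assumption: (R)-SEGPHOS in step 2 and the (S,S)-cobalt salen complex in step 18 are taken to be the antipodes that give (R)-4 and leave (R)-26; if either sense is opposite, the mirror-image ligand is used.

**Route**

Step 1
Reactants: 1 ethyl 2-(2-methyl-1,3-dioxolan-2-yl)acetate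
Product: 2 2-(2-methyl-1,3-dioxolan-2-yl)ethanol
Conditions: LiAlH4, Et2O, 0 °C
Reagents that add atoms: none
Why: Hydride reduction of the ester should give the primary alcohol and leave the ketal untouched.

Step 2
Reactants: 2 2-(2-methyl-1,3-dioxolan-2-yl)ethanol; 3 methyl 2-{[(tert-butoxycarbonyl)oxy]methyl}prop-2-enoate
Product: 4 (5R)-3-methylidene-5-[(2-methyl-1,3-dioxolan-2-yl)methyl]oxolan-2-one
Conditions: [Ir(cod)Cl]2 (2.5 mol%), (R)-SEGPHOS (5 mol%), 4-cyano-3-nitrobenzoic acid (10 mol%), Cs2CO3 (20 mol%), THF, 70 °C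
Reagents that add atoms: none
Why: Iridium-catalysed transfer-hydrogenative carbonyl 2-(alkoxycarbonyl)allylation from the alcohol oxidation level, followed by lactonization onto the methyl ester, should give the α-methylene lactone with C6 set by the chiral ligand.

Step 3
Reactants: 4 (5R)-3-methylidene-5-[(2-methyl-1,3-dioxolan-2-yl)methyl]oxolan-2-one
Product: 6 (5S)-3-(bromomethyl)-5-[(2-methyl-1,3-dioxolan-2-yl)methyl]furan-2(5H)-one, via dibromide 5 (not isolated)
Conditions: Br2, CH2Cl2, 0 °C; then DBU, 0 → 23 °C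
Reagents that add atoms: bromine, BrBr
Why: Bromine addition to the exocyclic alkene and E2 loss of HBr (C5–H, C4–Br) should give the endocyclic α-(bromomethyl)butenolide without touching C6.

Step 4
Reactants: 6 (5S)-3-(bromomethyl)-5-[(2-methyl-1,3-dioxolan-2-yl)methyl]furan-2(5H)-one; 7 methyl 2-methyl-3-oxobutanoate
Product: 9 ring A keto lactone (C1 ketone; C10 bearing β-CH3 and CO2CH3; γ-lactone C19(=O)–O–C6 cis-fused at C4–C5; 5α-H; 6S; C7–C8 as the dioxolane-protected acetonyl group), via keto ester enolate 8 (not isolated)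
Conditions: 7, NaH, THF, 0 °C; n-BuLi, 0 °C; 6, −78 °C; then t-BuOH (1 equiv), −78 → 23 °C; AcOH quench
Reagents that add atoms: none
Why: The acetoacetate dianion of 7 should be alkylated at its terminal carbon C2 by the primary allylic bromide of 6 (SN2, C2–C3), which leaves the chelated β-keto ester enolate 8 tethered to the α-carbon C4 of the butenolide; on warming this enolate should add through C10 to the β-carbon C5 (intramolecular Michael addition, C5–C10), and the lactone enolate is protonated by t-BuOH. The closest known reaction types are the γ-alkylation of acetoacetate dianions with allylic bromides and the alkylation–Michael [3+3] annulation of 1,3-dicarbonyl compounds with 2-(bromomethyl)enoates. Ring A (C1–C5, C10) closes in a 6-(enolendo)-endo-trig Michael mode through a Cope-like chair array C10=C1–C2–C3–C4=C5. C5 is set by attack on the butenolide face anti to the C7 side chain on C6; C10 is set by the chair, in which the metal chelate holds CO2CH3 syn to the enolate oxygen (outside, equatorial) and CH3 inside (axial), while H5 is inside by ring constraint, so CH3 and H5 end up trans as the trans-decalin requires; C4 stays an epimerizable CH. The step needs SN2 attack at CH2Br rather than SN2′ attack at the hindered, β-substituted C5 (favoured by the unhindered carbanion at −78 °C), and Michael rather than acyl attack of the enolate (acyl transfer to the non-enolizable C10 is reversible, the Michael adduct is not).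

Step 5
Reactants: 9 ring A keto lactone
Product: 11 1-deoxo lactone (as 9 with C1 = CH2), via C1 tosylhydrazone 10 (not isolated)
Conditions: TsNHNH2, EtOH, 60 °C; then catecholborane, CHCl3, 0 °C; NaOAc·3H2O, reflux
Reagents that add atoms: none
Why: Tosylhydrazone formation and catecholborane reduction (a mild Wolff–Kishner-type deoxygenation) should remove the C1 carbonyl without touching lactone, ester or ketal.

Step 6
Reactants: 11 1-deoxo lactone
Product: 12 4α-[(triisopropylsilyloxy)methyl] lactone (C18 installed; lactone carbonyl C19 β)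
Conditions: LiN(iPr)2, THF/DMPU, −78 °C; (triisopropylsiloxy)methyl chloride, −78 → −20 °C
Reagents that add atoms: (triisopropylsiloxy)methyl chloride, CC(C)[Si](OCCl)(C(C)C)C(C)C
Why: Alkylation of the only enolizable position (lactone enolate at C4) should occur on the convex face of the cis-fused bicycle, cis to H5, which places C18 α and makes C4 quaternary.

Step 7
Reactants: 12 4α-[(triisopropylsilyloxy)methyl] lactone
Product: 13 C19 lactol (anomer mixture)
Conditions: iBu2AlH (1.1 equiv), CH2Cl2, −78 °C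
Reagents that add atoms: none
Why: Half-reduction of the γ-lactone should stop at the lactol, the lactone being more electrophilic than the neopentyl methyl ester on C10.

Step 8
Reactants: 13 C19 lactol
Product: 15 ring A hydroxy ester (4β-CH3; 4α-CH2OTIPS; free 6-OH; CO2CH3 on C10), via C19 tosylhydrazone 14 (not isolated)
Conditions: TsNHNH2, THF, 50 °C; then catecholborane, CHCl3, 0 °C; NaOAc·3H2O, reflux
Reagents that add atoms: none
Why: Ring–chain tautomerism exposes the C19 aldehyde, whose tosylhydrazone should be reduced by catecholborane to the axial C19 methyl group (Wolff–Kishner-type deoxygenation), freeing the C6 hydroxyl.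

Step 9
Reactants: 15 ring A hydroxy ester
Product: 16 6-O-TBS ether of 15
Conditions: TBSOTf, 2,6-lutidine, CH2Cl2, 0 °C
Reagents that add atoms: tert-butyldimethylsilyl trifluoromethanesulfonate, CC(C)(C)[Si](C)(C)OS(=O)(=O)C(F)(F)F
Why: Silylation of the hindered secondary alcohol blocks later oxa-Michael addition of O6 to the enoate.

Step 10
Reactants: 16 6-O-TBS ether
Product: 17 C9 aldehyde
Conditions: iBu2AlH, toluene, −78 °C
Reagents that add atoms: none
Why: Partial reduction of the α-quaternary methyl ester should stop at the non-enolizable neopentyl aldehyde.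

Step 11
Reactants: 17 C9 aldehyde
Product: 18 tert-butyl (E)-enoate (C9=C11; C12 ester)
Conditions: Ph3P=CHCO2tBu, toluene, 100 °C
Reagents that add atoms: tert-butyl (triphenylphosphoranylidene)acetate, CC(C)(C)OC(=O)C=P(c1ccccc1)(c1ccccc1)c1ccccc1
Why: Wittig olefination with the stabilized ylide should give the (E)-enoate that will accept the C8 ketyl.

Step 12
Reactants: 18 tert-butyl (E)-enoate
Product: 19 C8 methyl ketone
Conditions: PPTS, acetone/H2O, 50 °C
Reagents that add atoms: water, O
Why: Mild ketal hydrolysis should unveil the methyl ketone while silyl ethers and the tert-butyl ester survive.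

Step 13
Reactants: 19 C8 methyl ketone
Product: 20 trans-decalin hydroxy ester (8α-OH; 8β-CH3; 9β-CH2CO2tBu; 6α-OTBS; 18-OTIPS)
Conditions: SmI2 (3 equiv), HMPA, t-BuOH, THF, −78 → 0 °C
Reagents that add atoms: none
Why: SmI2 ketyl–olefin cyclization (6-exo) should close ring B through a chair in which the bulky samarium-bound ketyl oxygen and the enoate arm are equatorial and anti, setting 8α-OH/8β-CH3 and 9α-H.

Step 14
Reactants: 20 trans-decalin hydroxy ester
Product: 21 8-O-TMS ether of 20
Conditions: 1-(trimethylsilyl)imidazole, CH2Cl2, 23 °C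
Reagents that add atoms: 1-(trimethylsilyl)imidazole, C[Si](C)(C)n1ccnc1
Why: Silylation of the tertiary alcohol prevents its cyclization onto C12 (tetrahydrofuran formation) during the later activation.

Step 15
Reactants: 21 8-O-TMS ether
Product: 22 C12 primary alcohol
Conditions: LiAlH4, Et2O, 0 → 23 °C
Reagents that add atoms: none
Why: Hydride reduction of the tert-butyl ester should give the primary alcohol with the silyl ethers intact.

Step 16
Reactants: 22 C12 primary alcohol
Product: 23 C12 primary iodide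
Conditions: I2, PPh3, imidazole, CH2Cl2, 0 °C
Reagents that add atoms: iodine, II
Why: Appel-type iodination converts the only free, primary alcohol into the iodide.

Step 17
Reactants: 24 2-methyl-2-vinyl-1,3-dioxolane
Product: 25 rac-2-methyl-2-(oxiran-2-yl)-1,3-dioxolane
Conditions: mCPBA, NaHCO3, CH2Cl2, 0 → 23 °C
Reagents that add atoms: 3-chloroperbenzoic acid, OOC(=O)c1cccc(Cl)c1
Why: Prilezhaev epoxidation of the terminal alkene.

Step 18
Reactants: 25 rac-2-methyl-2-(oxiran-2-yl)-1,3-dioxolane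
Product: 26 (R)-2-methyl-2-(oxiran-2-yl)-1,3-dioxolane
Conditions: (S,S)-[N,N′-bis(3,5-di-tert-butylsalicylidene)-1,2-cyclohexanediaminato]cobalt acetate (0.5 mol%), H2O (0.55 equiv), THF, 0 → 23 °C
Reagents that add atoms: none
Why: Hydrolytic kinetic resolution of the terminal epoxide should leave the (R)-epoxide, which carries the future C16 configuration.

Step 19
Reactants: 26 (R)-2-methyl-2-(oxiran-2-yl)-1,3-dioxolane
Product: 27 (1R)-1-(2-methyl-1,3-dioxolan-2-yl)pent-3-yn-1-ol
Conditions: 1-propynyllithium, BF3·OEt2, THF, −78 °C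
Reagents that add atoms: 1-propynyllithium, [Li]C#CC
Why: BF3-assisted opening of the epoxide by the alkynyllithium at the terminal carbon keeps the C16 configuration.

Step 20
Reactants: 27 (1R)-1-(2-methyl-1,3-dioxolan-2-yl)pent-3-yn-1-ol
Product: 29 (3R,5E)-3-hydroxy-6-iodohept-5-en-2-one, via ketal vinyl iodide 28 (not isolated)
Conditions: Cp2Zr(H)Cl (3 equiv), THF, 23 → 40 °C; I2, 0 °C; then 2 M HCl, THF, 23 °C
Reagents that add atoms: iodine, II; water, O
Why: Syn hydrozirconation of the 2-alkyne, equilibrating zirconium to the methyl-bearing carbon, then iodinolysis with retention should give the (E)-2-iodoalkene, and acid hydrolysis frees the methyl ketone.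

Step 21
Reactants: 29 (3R,5E)-3-hydroxy-6-iodohept-5-en-2-one
Product: 30 (5R)-5-[(2E)-3-iodobut-2-en-1-yl]-4-methylfuran-2(5H)-one
Conditions: Ph3P=C=C=O, toluene, 110 °C
Reagents that add atoms: (triphenylphosphoranylidene)ketene, O=C=C=P(c1ccccc1)(c1ccccc1)c1ccccc1
Why: O-Acylation of the α-hydroxy ketone by the ketene ylide and intramolecular Wittig reaction with the methyl ketone should build the 4-methylbutenolide without touching C16.

Step 22
Reactants: 23 C12 primary iodide; 30 (5R)-5-[(2E)-3-iodobut-2-en-1-yl]-4-methylfuran-2(5H)-one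
Product: 32 tris-silyl ether of the target (18-OTIPS; 6-OTBS; 8-OTMS), via alkylzinc iodide 31 (not isolated)
Conditions: 23, Zn dust, LiCl, THF, 40 °C; then 30, Pd(PPh3)4 (5 mol%), THF, 40 °C
Reagents that add atoms: none
Why: Zinc insertion and Negishi sp3–sp2 coupling under neutral conditions should join C12 to C13 with retention of the (E)-alkene and tolerate the butenolide.

Step 23
Reactants: 32 tris-silyl ether of the target
Product: 33 target triol (CNP0147582.1)
Conditions: HF·pyridine, THF/pyridine, 0 → 40 °C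
Reagents that add atoms: none
Why: Global desilylation under mildly acidic fluoride conditions should free the three hydroxyls without epimerizing the butenolide.

**Compound list**

1 | ethyl 2-(2-methyl-1,3-dioxolan-2-yl)acetate | CCOC(=O)CC1(C)OCCO1 | starting material
2 | 2-(2-methyl-1,3-dioxolan-2-yl)ethanol | OCCC1(C)OCCO1 | intermediate
3 | methyl 2-{[(tert-butoxycarbonyl)oxy]methyl}prop-2-enoate | COC(=O)C(=C)COC(=O)OC(C)(C)C | starting material
4 | (5R)-3-methylidene-5-[(2-methyl-1,3-dioxolan-2-yl)methyl]oxolan-2-one | C=C1C[C@H](CC2(C)OCCO2)OC1=O | intermediate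
5 | (5S)-3-bromo-3-(bromomethyl)-5-[(2-methyl-1,3-dioxolan-2-yl)methyl]oxolan-2-one (C3 mixture) | BrCC1(Br)C[C@H](CC2(C)OCCO2)OC1=O | intermediate
6 | (5S)-3-(bromomethyl)-5-[(2-methyl-1,3-dioxolan-2-yl)methyl]furan-2(5H)-one | BrCC1=C[C@H](CC2(C)OCCO2)OC1=O | intermediate
7 | methyl 2-methyl-3-oxobutanoate | COC(=O)C(C)C(C)=O | starting material
8 | methyl 2-methyl-3-oxo-5-{(5S)-5-[(2-methyl-1,3-dioxolan-2-yl)methyl]-2-oxo-2,5-dihydrofuran-3-yl}pentanoate (formed as its enolate) | COC(=O)C(C)C(=O)CCC1=C[C@H](CC2(C)OCCO2)OC1=O | intermediate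
9 | ring A keto lactone (C1 ketone; 10β-CH3; CO2CH3 on C10; C19 lactone to O6; 5α-H; 4α-H) | COC(=O)[C@@]1(C)C(=O)CC[C@@H]2C(=O)O[C@@H](CC3(C)OCCO3)[C@H]12 | intermediate
10 | C1 tosylhydrazone of 9 | COC(=O)[C@@]1(C)C(=NNS(=O)(=O)c2ccc(C)cc2)CC[C@@H]2C(=O)O[C@@H](CC3(C)OCCO3)[C@H]12 | intermediate
11 | 1-deoxo lactone | COC(=O)[C@@]1(C)CCC[C@@H]2C(=O)O[C@@H](CC3(C)OCCO3)[C@H]12 | intermediate
12 | 4α-[(triisopropylsilyloxy)methyl] lactone | COC(=O)[C@@]1(C)CCC[C@]2(CO[Si](C(C)C)(C(C)C)C(C)C)C(=O)O[C@@H](CC3(C)OCCO3)[C@H]12 | intermediate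
13 | C19 lactol (anomer mixture) | COC(=O)[C@@]1(C)CCC[C@]2(CO[Si](C(C)C)(C(C)C)C(C)C)C(O)O[C@@H](CC3(C)OCCO3)[C@H]12 | intermediate
14 | open-chain C19 tosylhydrazone with free 6-OH | COC(=O)[C@@]1(C)CCC[C@@](C=NNS(=O)(=O)c2ccc(C)cc2)(CO[Si](C(C)C)(C(C)C)C(C)C)[C@@H]1[C@@H](O)CC3(C)OCCO3 | intermediate
15 | ring A hydroxy ester (4β-CH3; 4α-CH2OTIPS; 6-OH) | COC(=O)[C@@]1(C)CCC[C@@](C)(CO[Si](C(C)C)(C(C)C)C(C)C)[C@@H]1[C@@H](O)CC2(C)OCCO2 | intermediate
16 | 6-O-TBS ether of 15 | COC(=O)[C@@]1(C)CCC[C@@](C)(CO[Si](C(C)C)(C(C)C)C(C)C)[C@@H]1[C@@H](O[Si](C)(C)C(C)(C)C)CC2(C)OCCO2 | intermediate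
17 | C9 aldehyde | O=C[C@@]1(C)CCC[C@@](C)(CO[Si](C(C)C)(C(C)C)C(C)C)[C@@H]1[C@@H](O[Si](C)(C)C(C)(C)C)CC2(C)OCCO2 | intermediate
18 | tert-butyl (E)-enoate (C9=C11) | CC(C)(C)OC(=O)/C=C/[C@@]1(C)CCC[C@@](C)(CO[Si](C(C)C)(C(C)C)C(C)C)[C@@H]1[C@@H](O[Si](C)(C)C(C)(C)C)CC2(C)OCCO2 | intermediate
19 | C8 methyl ketone | CC(C)(C)OC(=O)/C=C/[C@@]1(C)CCC[C@@](C)(CO[Si](C(C)C)(C(C)C)C(C)C)[C@@H]1[C@@H](O[Si](C)(C)C(C)(C)C)CC(C)=O | intermediate
20 | trans-decalin hydroxy ester (8α-OH; 9β-CH2CO2tBu) | CC(C)(C)OC(=O)C[C@@H]1[C@@]2(C)CCC[C@@](C)(CO[Si](C(C)C)(C(C)C)C(C)C)[C@@H]2[C@@H](O[Si](C)(C)C(C)(C)C)C[C@@]1(C)O | intermediate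
21 | 8-O-TMS ether of 20 | CC(C)(C)OC(=O)C[C@@H]1[C@@]2(C)CCC[C@@](C)(CO[Si](C(C)C)(C(C)C)C(C)C)[C@@H]2[C@@H](O[Si](C)(C)C(C)(C)C)C[C@@]1(C)O[Si](C)(C)C | intermediate
22 | C12 primary alcohol | OCC[C@@H]1[C@@]2(C)CCC[C@@](C)(CO[Si](C(C)C)(C(C)C)C(C)C)[C@@H]2[C@@H](O[Si](C)(C)C(C)(C)C)C[C@@]1(C)O[Si](C)(C)C | intermediate
23 | C12 primary iodide | ICC[C@@H]1[C@@]2(C)CCC[C@@](C)(CO[Si](C(C)C)(C(C)C)C(C)C)[C@@H]2[C@@H](O[Si](C)(C)C(C)(C)C)C[C@@]1(C)O[Si](C)(C)C | intermediate
24 | 2-methyl-2-vinyl-1,3-dioxolane | C=CC1(C)OCCO1 | starting material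
25 | rac-2-methyl-2-(oxiran-2-yl)-1,3-dioxolane | CC1(C2CO2)OCCO1 | intermediate
26 | (R)-2-methyl-2-(oxiran-2-yl)-1,3-dioxolane | CC1([C@H]2CO2)OCCO1 | intermediate
27 | (1R)-1-(2-methyl-1,3-dioxolan-2-yl)pent-3-yn-1-ol | CC#CC[C@@H](O)C1(C)OCCO1 | intermediate
28 | (1R,3E)-4-iodo-1-(2-methyl-1,3-dioxolan-2-yl)pent-3-en-1-ol | C/C(I)=C\C[C@@H](O)C1(C)OCCO1 | intermediate
29 | (3R,5E)-3-hydroxy-6-iodohept-5-en-2-one | CC(=O)[C@H](O)C/C=C(\C)I | intermediate
30 | (5R)-5-[(2E)-3-iodobut-2-en-1-yl]-4-methylfuran-2(5H)-one | CC1=CC(=O)O[C@@H]1C/C=C(\C)I | intermediate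
31 | C12 alkylzinc iodide from 23 | I[Zn]CC[C@@H]1[C@@]2(C)CCC[C@@](C)(CO[Si](C(C)C)(C(C)C)C(C)C)[C@@H]2[C@@H](O[Si](C)(C)C(C)(C)C)C[C@@]1(C)O[Si](C)(C)C | intermediate
32 | tris-silyl ether of the target | CC1=CC(=O)O[C@@H]1C/C=C(\C)CC[C@@H]1[C@@]2(C)CCC[C@@](C)(CO[Si](C(C)C)(C(C)C)C(C)C)[C@@H]2[C@@H](O[Si](C)(C)C(C)(C)C)C[C@@]1(C)O[Si](C)(C)C | intermediate
33 | CNP0147582.1 | CC1=CC(=O)O[C@@H]1C/C=C(\C)CC[C@@H]1[C@@]2(C)CCC[C@@](C)(CO)[C@@H]2[C@@H](O)C[C@@]1(C)O | target

**Totals**

Total step count: 23. Longest linear sequence: 18 steps (steps 1–16, 22, 23).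

**Steps most likely to fail**

Step 4. The dianion may deprotonate the γ-hydrogen of the butenolide or attack C5 in conjugate (SN2′) fashion, and the ring closure may not discriminate cleanly between chair and boat. Fallback (from 6 and 7, back at 9): 7 would be converted into the bis(silyl) dienol ether F1 (Et3N, TMSCl; then LiN(iPr)2, TMSCl). F1 would be alkylated at its terminal carbon by bromide 6 under ZnBr2 catalysis (vinylogous Mukaiyama-type alkylation) to give keto ester 8 as an isolated compound after aqueous work-up. 8 would then be cyclized to 9 in a separate step with catalytic Cs2CO3 in MeCN, or as its silyl enol ether with TiCl4 (Mukaiyama–Michael), so that no strongly basic carbanion meets the butenolide.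

Step 13. The ketyl may be reduced to the alcohol before it cyclizes, or ring B may close through the alternative chair with the ketyl oxygen axial (8-epimer). Fallback (from 18, back at 33): 18 would be reduced with iBu2AlH to allylic alcohol F3, converted with CBr4/PPh3 into allylic bromide F4, and deketalized (PPTS, aqueous acetone) to bromo ketone F5. An intramolecular Nozaki–Hiyama allylation (CrCl2, THF), with C9 as the γ-carbon of the allylchromium, would close ring B to vinyl carbinol F6. Hydroboration with 9-BBN and B-alkyl Suzuki coupling with 30 (Pd(dppf)Cl2, K3PO4) would give the coupled bis-silyl ether F7, and HF·pyridine would give 33.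

Step 6. Enolization at the hindered ring-fusion carbon may be sluggish, and O-alkylation or attack on the concave face may compete. Fallback (from 11, back at 12): the lithium enolate of 11 would be trapped with monomeric formaldehyde gas in an aldol reaction to give the hydroxymethyl lactone F2, which would be silylated with TIPSOTf/2,6-lutidine to give 12.

Further compounds
F1 | step 4 | 1-methoxy-2-methyl-1,3-bis(trimethylsilyloxy)buta-1,3-diene | COC(O[Si](C)(C)C)=C(C)C(=C)O[Si](C)(C)C
F2 | step 6 | 4α-(hydroxymethyl) lactone | COC(=O)[C@@]1(C)CCC[C@]2(CO)C(=O)O[C@@H](CC3(C)OCCO3)[C@H]12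
F3 | step 13 | allylic alcohol from 18 (C12-OH) | OC/C=C/[C@@]1(C)CCC[C@@](C)(CO[Si](C(C)C)(C(C)C)C(C)C)[C@@H]1[C@@H](O[Si](C)(C)C(C)(C)C)CC2(C)OCCO2
F4 | step 13 | allylic bromide (C12-Br) | BrC/C=C/[C@@]1(C)CCC[C@@](C)(CO[Si](C(C)C)(C(C)C)C(C)C)[C@@H]1[C@@H](O[Si](C)(C)C(C)(C)C)CC2(C)OCCO2
F5 | step 13 | bromo ketone (C8 methyl ketone) | BrC/C=C/[C@@]1(C)CCC[C@@](C)(CO[Si](C(C)C)(C(C)C)C(C)C)[C@@H]1[C@@H](O[Si](C)(C)C(C)(C)C)CC(C)=O
F6 | step 13 | 9β-vinyl decalin-8α-ol | C=C[C@@H]1[C@@]2(C)CCC[C@@](C)(CO[Si](C(C)C)(C(C)C)C(C)C)[C@@H]2[C@@H](O[Si](C)(C)C(C)(C)C)C[C@@]1(C)O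
F7 | step 13 | coupled bis-silyl ether (8-OH free) | CC1=CC(=O)O[C@@H]1C/C=C(\C)CC[C@@H]1[C@@]2(C)CCC[C@@](C)(CO[Si](C(C)C)(C(C)C)C(C)C)[C@@H]2[C@@H](O[Si](C)(C)C(C)(C)C)C[C@@]1(C)O
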